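The tetrahydrofuran ring (O–C7'–C8'–C8–C9) carries C9' on C8' and C7 on C8 cis to each other and trans to the C7' aryl group, and C7 is an aryl carbinol. That pattern is read as a reduced lactone C9'(=O)–O–C7, itself the Baeyer–Villiger product of a cis-fused cyclobutanone. The key step therefore adds an arylketene across C8'=C8 of an enantiopure 2-aryl-2,5-dihydrofuran, forming C8'–C9' and C8–C7, the four-membered ring and three stereocentres (C8', C8, C7) at once. The precursor pair is the (S)-dihydrofuran made from vanillin (phenol silylated) and the ketene released from silylated homovanillic acid chloride.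

Key step: step 8

Remark on numbering: lignan numbering is used for the tetrahydrofuran series (ring O–C7'–C8'–C8–C9, C9' on C8', C7 on C8). In bicyclic nomenclature the key-step product is a 4,7-diaryl-3-oxabicyclo[3.2.0]heptan-6-one: carbonyl C6 (= C9') is bonded to ring-fusion carbon C5 (= C8') next to aryl-bearing C4 (= C7'), and aryl-bearing C7 is bonded to C1 (= C8).

Assumption on protecting groups: the phenol of the dihydrofuran ring is carried as a triisopropylsilyl ether, because it must survive a Grignard reagent and NaH/alkoxide. The phenol of the ketene ring is carried as a tert-butyldimethylsilyl ether, because its silyl ester exchanges directly to the acid chloride. Both are removed together in the last step.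

Step 1
Reactants: 1 vanillin
Product: 2 3-methoxy-4-(triisopropylsilyloxy)benzaldehyde
Conditions: i-Pr3SiCl (1.2 equiv), imidazole (2.5 equiv), DMF, rt
Reagents that add atoms: triisopropylsilyl chloride, CC(C)[Si](Cl)(C(C)C)C(C)C
Why: Silylation of a phenol (substitution at silicon with imidazole as base and silyl-transfer agent) should give a bulky aryl silyl ether that resists the organomagnesium and alkoxide reagents of the next steps.

Step 2
Reactants: 2 3-methoxy-4-(triisopropylsilyloxy)benzaldehyde; 3 vinylmagnesium bromide
Product: 4 rac-1-[3-methoxy-4-(triisopropylsilyloxy)phenyl]prop-2-en-1-ol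
Conditions: CH2=CHMgBr (1.3 equiv), THF, −78 → 0 °C; aq. NH4Cl
Reagents that add atoms: none
Why: Grignard 1,2-addition to the aldehyde should give the racemic secondary allylic alcohol, the aryl silyl ether being inert at low temperature and the mild quench avoiding ionisation of the electron-rich benzylic alcohol.

Step 3
Reactants: 4 rac-1-[3-methoxy-4-(triisopropylsilyloxy)phenyl]prop-2-en-1-ol
Product: 5 (S)-1-[3-methoxy-4-(triisopropylsilyloxy)phenyl]prop-2-en-1-ol
Conditions: immobilized Candida antarctica lipase B, vinyl acetate (3 equiv), t-BuOMe, 30 °C, stopped just past half conversion; chromatography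
Reagents that add atoms: none
Why: Lipase-catalysed kinetic resolution by transesterification should acetylate the (R)-enantiomer much faster (aryl as the large and vinyl as the medium carbinol substituent), so the unreacted (S)-alcohol, which carries the C7' configuration, should be recovered in high enantiomeric purity under neutral conditions.

Step 4
Reactants: 5 (S)-1-[3-methoxy-4-(triisopropylsilyloxy)phenyl]prop-2-en-1-ol; 6 allyl bromide
Product: 7 triisopropyl{2-methoxy-4-[(1S)-1-(prop-2-en-1-yloxy)prop-2-en-1-yl]phenoxy}silane
Conditions: NaH (1.3 equiv), THF, 0 °C; then allyl bromide (1.5 equiv), Bu4NI (5 mol %), 0 °C → rt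
Reagents that add atoms: none
Why: Williamson ether synthesis (SN2 displacement of the primary allylic bromide by the sodium alkoxide) should form the diallyl-type ether without touching the stereocentre, and the triisopropylsilyl aryl ether should withstand the alkoxide.

Step 5
Reactants: 7 triisopropyl{2-methoxy-4-[(1S)-1-(prop-2-en-1-yloxy)prop-2-en-1-yl]phenoxy}silane
Product: 8 (S)-2-[3-methoxy-4-(triisopropylsilyloxy)phenyl]-2,5-dihydrofuran
Conditions: second-generation Grubbs catalyst RuCl2(=CHPh)(PCy3)(H2IMes) (2 mol %), CH2Cl2 (0.02 M), 40 °C, short reaction time; product kept under argon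
Reagents that add atoms: none
Why: Ring-closing olefin metathesis of the 1,6-diene should close the five-membered ring with loss of ethene, C7' taking no part and keeping its configuration.

Step 6
Reactants: 9 homovanillic acid
Product: 10 tert-butyldimethylsilyl [4-(tert-butyldimethylsilyloxy)-3-methoxyphenyl]acetate
Conditions: t-BuMe2SiCl (2.3 equiv), imidazole (5 equiv), DMF, rt; pentane extraction, cold water wash
Reagents that add atoms: tert-butyldimethylsilyl chloride, CC(C)(C)[Si](C)(C)Cl
Why: Silylation of both the phenol and the carboxylic acid should give the aryl silyl ether together with a silyl ester that serves as a neutral acid chloride precursor.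

Step 7
Reactants: 10 tert-butyldimethylsilyl [4-(tert-butyldimethylsilyloxy)-3-methoxyphenyl]acetate
Product: 11 [4-(tert-butyldimethylsilyloxy)-3-methoxyphenyl]acetyl chloride
Conditions: (COCl)2 (1.2 equiv), DMF (cat.), CH2Cl2, 0 °C → rt; evaporation under high vacuum, used crude
Reagents that add atoms: oxalyl chloride, O=C(Cl)C(Cl)=O
Why: Acyl substitution through the chloroiminium chloride formed from DMF should exchange the silyl ester directly for the acid chloride, releasing the silyl chloride and no HCl, so the aryl silyl ether is not endangered.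

Step 8
Reactants: 8 (S)-2-[3-methoxy-4-(triisopropylsilyloxy)phenyl]-2,5-dihydrofuran; 11 [4-(tert-butyldimethylsilyloxy)-3-methoxyphenyl]acetyl chloride
Product: 13 (1R,4S,5S,7R)-7-[4-(tert-butyldimethylsilyloxy)-3-methoxyphenyl]-4-[3-methoxy-4-(triisopropylsilyloxy)phenyl]-3-oxabicyclo[3.2.0]heptan-6-one, via arylketene 12 (not isolated)
Conditions: 8 (1 equiv), i-Pr2NEt (3.5 equiv), toluene (1 M in 8), 80 °C; 11 (3 equiv) in toluene by syringe pump over 10 h
Reagents that add atoms: none
Why: The hindered amine dehydrochlorinates 11 to arylketene 12, which adds to C8'=C8 of 8 in a concerted but asynchronous thermal ketene–alkene (2+2) cycloaddition, the reaction type by which aryl- and alkylketenes give endo-substituted bicyclo[3.2.0]heptanones with cyclic alkenes. The cyclobutanone ring C8'–C9'(=O)–C7–C8 is closed by the two new bonds C8'–C9' and C8–C7, suprafacially on the alkene and antarafacially on the ketene, so the ring fusion is cis and C8' and C8 are set together. Their absolute sense follows from attack on the face anti to the C7' aryl group, which blocks one side of the nearly planar dihydrofuran next to C8'. C7 is set by the perpendicular approach, in which the ketene hydrogen points toward the ring and the aryl group away from it, so that bond rotation on closure leaves the aryl group on the concave (endo) face as the kinetic product. The step needs face, orientation and endo selectivity; orientation is the least secure, resting on the small carbonyl carbon being better accommodated next to C7' than the ArCH terminus, and the regioisomer would be removed by chromatography. Slow addition of 11 keeps the ketene dilute against dimerisation, and the hindered base at moderate temperature limits epimerisation of the endo aryl ketone.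

Step 9
Reactants: 13 (1R,4S,5S,7R)-7-[4-(tert-butyldimethylsilyloxy)-3-methoxyphenyl]-4-[3-methoxy-4-(triisopropylsilyloxy)phenyl]-3-oxabicyclo[3.2.0]heptan-6-one
Product: 14 (1S,4R,5R,8S)-4-[4-(tert-butyldimethylsilyloxy)-3-methoxyphenyl]-8-[3-methoxy-4-(triisopropylsilyloxy)phenyl]-3,7-dioxabicyclo[3.3.0]octan-2-one
Conditions: mCPBA (1.3 equiv), NaHCO3 (3 equiv), CH2Cl2, 0 °C
Reagents that add atoms: mCPBA (3-chloroperoxybenzoic acid), O=C(OO)c1cccc(Cl)c1
Why: In this Baeyer–Villiger oxidation of a strained ketone the secondary benzylic C7, activated by its electron-rich aryl group, should migrate in the Criegee intermediate in preference to C8', which is deactivated by the β-oxygen, and it migrates with retention, which fixes the 7R configuration, while the cold buffered medium avoids enolisation at C7.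

Step 10
Reactants: 14 (1S,4R,5R,8S)-4-[4-(tert-butyldimethylsilyloxy)-3-methoxyphenyl]-8-[3-methoxy-4-(triisopropylsilyloxy)phenyl]-3,7-dioxabicyclo[3.3.0]octan-2-one
Product: 15 [(2S,3R,4R)-4-{(R)-[4-(tert-butyldimethylsilyloxy)-3-methoxyphenyl](hydroxy)methyl}-2-[3-methoxy-4-(triisopropylsilyloxy)phenyl]oxolan-3-yl]methanol
Conditions: LiBH4 (2.5 equiv), THF, 0 °C → rt; aq. NH4Cl
Reagents that add atoms: none
Why: Hydride reduction of the lactone with LiBH4 should turn C9' into CH2OH and free the C7 hydroxyl without breaking the C7–O bond, so all four stereocentres are kept and the aryl silyl ethers are untouched.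

Step 11
Reactants: 15 [(2S,3R,4R)-4-{(R)-[4-(tert-butyldimethylsilyloxy)-3-methoxyphenyl](hydroxy)methyl}-2-[3-methoxy-4-(triisopropylsilyloxy)phenyl]oxolan-3-yl]methanol
Product: 16 [(2S,3R,4R)-2-(4-hydroxy-3-methoxyphenyl)-4-[(R)-hydroxy(4-hydroxy-3-methoxyphenyl)methyl]oxolan-3-yl]methanol
Conditions: Bu4NF (2.4 equiv), AcOH (2.4 equiv), THF, 0 °C
Reagents that add atoms: none
Why: Fluoride-induced cleavage of both aryl silyl ethers should free the two phenols, the acetic acid buffer suppressing phenoxide-driven quinone methide formation at C7 and C7', so that no stereocentre is disturbed.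

Compound list
1 | vanillin (4-hydroxy-3-methoxybenzaldehyde) | COc1cc(C=O)ccc1O | starting material
2 | 3-methoxy-4-(triisopropylsilyloxy)benzaldehyde | COc1cc(C=O)ccc1O[Si](C(C)C)(C(C)C)C(C)C | intermediate
3 | vinylmagnesium bromide | C=C[Mg]Br | starting material
4 | rac-1-[3-methoxy-4-(triisopropylsilyloxy)phenyl]prop-2-en-1-ol | COc1cc(C(O)C=C)ccc1O[Si](C(C)C)(C(C)C)C(C)C | intermediate
5 | (S)-1-[3-methoxy-4-(triisopropylsilyloxy)phenyl]prop-2-en-1-ol | COc1cc([C@@H](O)C=C)ccc1O[Si](C(C)C)(C(C)C)C(C)C | intermediate
6 | allyl bromide (3-bromoprop-1-ene) | C=CCBr | starting material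
7 | triisopropyl{2-methoxy-4-[(1S)-1-(prop-2-en-1-yloxy)prop-2-en-1-yl]phenoxy}silane | COc1cc([C@@H](OCC=C)C=C)ccc1O[Si](C(C)C)(C(C)C)C(C)C | intermediate
8 | (S)-2-[3-methoxy-4-(triisopropylsilyloxy)phenyl]-2,5-dihydrofuran | COc1cc([C@H]2OCC=C2)ccc1O[Si](C(C)C)(C(C)C)C(C)C | intermediate
9 | homovanillic acid, (4-hydroxy-3-methoxyphenyl)acetic acid | COc1cc(CC(=O)O)ccc1O | starting material
10 | tert-butyldimethylsilyl [4-(tert-butyldimethylsilyloxy)-3-methoxyphenyl]acetate | COc1cc(CC(=O)O[Si](C)(C)C(C)(C)C)ccc1O[Si](C)(C)C(C)(C)C | intermediate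
11 | [4-(tert-butyldimethylsilyloxy)-3-methoxyphenyl]acetyl chloride | COc1cc(CC(Cl)=O)ccc1O[Si](C)(C)C(C)(C)C | intermediate
12 | [4-(tert-butyldimethylsilyloxy)-3-methoxyphenyl]ketene, formed in the flask | COc1cc(C=C=O)ccc1O[Si](C)(C)C(C)(C)C | intermediate
13 | (1R,4S,5S,7R)-7-[4-(tert-butyldimethylsilyloxy)-3-methoxyphenyl]-4-[3-methoxy-4-(triisopropylsilyloxy)phenyl]-3-oxabicyclo[3.2.0]heptan-6-one; cis-fused, four-membered ring anti to the C4 aryl group, C7 aryl group endo | COc1cc([C@H]2OC[C@@H]3[C@H](c4ccc(O[Si](C)(C)C(C)(C)C)c(OC)c4)C(=O)[C@H]23)ccc1O[Si](C(C)C)(C(C)C)C(C)C | intermediate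
14 | (1S,4R,5R,8S)-4-[4-(tert-butyldimethylsilyloxy)-3-methoxyphenyl]-8-[3-methoxy-4-(triisopropylsilyloxy)phenyl]-3,7-dioxabicyclo[3.3.0]octan-2-one; cis-fused lactone C9'(=O)–O–C7, C4 aryl group endo, C8 aryl group exo | COc1cc([C@H]2OC[C@@H]3[C@H](c4ccc(O[Si](C)(C)C(C)(C)C)c(OC)c4)OC(=O)[C@H]23)ccc1O[Si](C(C)C)(C(C)C)C(C)C | intermediate
15 | [(2S,3R,4R)-4-{(R)-[4-(tert-butyldimethylsilyloxy)-3-methoxyphenyl](hydroxy)methyl}-2-[3-methoxy-4-(triisopropylsilyloxy)phenyl]oxolan-3-yl]methanol | COc1cc([C@H]2OC[C@H]([C@@H](O)c3ccc(O[Si](C)(C)C(C)(C)C)c(OC)c3)[C@@H]2CO)ccc1O[Si](C(C)C)(C(C)C)C(C)C | intermediate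
16 | [(2S,3R,4R)-2-(4-hydroxy-3-methoxyphenyl)-4-[(R)-hydroxy(4-hydroxy-3-methoxyphenyl)methyl]oxolan-3-yl]methanol | COc1cc([C@H]2OC[C@H]([C@@H](O)c3ccc(O)c(OC)c3)[C@@H]2CO)ccc1O | target

Total step count: 11. Longest linear sequence: 9 steps (steps 1–5 and 8–11, from vanillin); the ketene branch contributes steps 6 and 7.

Steps most likely to fail

Step 8. The ketene may dimerise faster than it adds to a non-activated alkene, orientation or facial control may be incomplete, and the amine may epimerise the endo aryl ketone to the more stable exo isomer. The fallback sets out from 10 and 8 and returns at 13. Silyl ester 10 would be deprotonated with LiN(SiMe3)2 in THF at −78 °C and the enolate added to N-chlorosuccinimide to give tert-butyldimethylsilyl chloro[4-(tert-butyldimethylsilyloxy)-3-methoxyphenyl]acetate F1. Oxalyl chloride with catalytic DMF would convert this into chloro[4-(tert-butyldimethylsilyloxy)-3-methoxyphenyl]acetyl chloride F2. Et3N in refluxing CH2Cl2 in the presence of 8 would release chloro[4-(tert-butyldimethylsilyloxy)-3-methoxyphenyl]ketene F3, a halogenated ketene electrophilic enough for unactivated alkenes. It should add across C8'=C8 on the same face and in the same orientation to give 7-chloro-7-[4-(tert-butyldimethylsilyloxy)-3-methoxyphenyl]-4-[3-methoxy-4-(triisopropylsilyloxy)phenyl]-3-oxabicyclo[3.2.0]heptan-6-one F4, with either configuration at C7. Zn dust in AcOH at room temperature would then replace chlorine by hydrogen through the zinc enolate, whose protonation on the open convex face leaves the aryl group endo, giving 13.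

Step 9. The ring-fusion carbon C8' may migrate in place of C7, C7 may be scrambled by enolisation before oxygen insertion, or the electron-rich arenes may be oxidised. The fallback sets out from 13 and returns at 15, bypassing 14. Irradiation of 13 through Pyrex (medium-pressure mercury lamp) in aqueous MeCN should cleave the weaker C9'–C7 bond (Norrish α-cleavage next to the benzylic carbon). The acyl–benzyl diradical should reclose on oxygen with retention at C7 to an oxacarbene, which water traps as the lactol 4-[4-(tert-butyldimethylsilyloxy)-3-methoxyphenyl]-8-[3-methoxy-4-(triisopropylsilyloxy)phenyl]-3,7-dioxabicyclo[3.3.0]octan-2-ol F5 (both anomers). NaBH4 in MeOH at 0 °C would reduce F5 through its open hydroxy aldehyde form to diol 15.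

Step 3. Acylation may be slow or poorly selective with this bulky aryl group, so that the recovered alcohol is not enantiopure.

Further compounds
F1 | step 8 | tert-butyldimethylsilyl chloro[4-(tert-butyldimethylsilyloxy)-3-methoxyphenyl]acetate (racemic) | COc1cc(C(Cl)C(=O)O[Si](C)(C)C(C)(C)C)ccc1O[Si](C)(C)C(C)(C)C
F2 | step 8 | chloro[4-(tert-butyldimethylsilyloxy)-3-methoxyphenyl]acetyl chloride (racemic) | COc1cc(C(Cl)C(Cl)=O)ccc1O[Si](C)(C)C(C)(C)C
F3 | step 8 | chloro[4-(tert-butyldimethylsilyloxy)-3-methoxyphenyl]ketene | COc1cc(C(Cl)=C=O)ccc1O[Si](C)(C)C(C)(C)C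
F4 | step 8 | 7-chloro-7-[4-(tert-butyldimethylsilyloxy)-3-methoxyphenyl]-4-[3-methoxy-4-(triisopropylsilyloxy)phenyl]-3-oxabicyclo[3.2.0]heptan-6-one (ring carbons as in 13, C7 undefined) | COc1cc([C@H]2OC[C@@H]3C(Cl)(c4ccc(O[Si](C)(C)C(C)(C)C)c(OC)c4)C(=O)[C@H]23)ccc1O[Si](C(C)C)(C(C)C)C(C)C
F5 | step 9 | 4-[4-(tert-butyldimethylsilyloxy)-3-methoxyphenyl]-8-[3-methoxy-4-(triisopropylsilyloxy)phenyl]-3,7-dioxabicyclo[3.3.0]octan-2-ol (lactol of 14, both anomers) | COc1cc([C@H]2OC[C@@H]3[C@H](c4ccc(O[Si](C)(C)C(C)(C)C)c(OC)c4)OC(O)[C@H]23)ccc1O[Si](C(C)C)(C(C)C)C(C)C
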